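Ring C of the flavan (O1, C2, C3, C4, C4a, C8a) is disconnected at C3–C4 by inserting a nitrogen atom between these carbons. The precursor is the seven-membered (2R)-2-aryl-2,3,4,5-tetrahydro-1,4-benzoxazepine 23, built from ring-A aldehyde 20 and ring-B/D amino alcohol 14 by reductive amination and copper-catalysed O-arylation. Nitrogen deletion then contracts the ring by one atom and forges C3–C4 in one operation. It exploits C4 being benzylic on ring A and para to O7, and it leaves the O1–C2 stereocentre, set by an asymmetric Henry reaction, untouched. The ring-D carbinol comes from Jacobsen–Katsuki epoxidation of a chromene.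

Key step: step 15

Assumption: the target is (2S) at the flavan carbon and (3S) at the ring-D carbinol as drawn, and 2-bromo-4,5-dihydroxybenzaldehyde 1 is taken as a commercial starting material.

Step 1
Reactants: 1 2-bromo-4,5-dihydroxybenzaldehyde; 2 3-chloro-3-methylbut-1-yne
Product: 3 2-bromo-5-hydroxy-4-[(2-methylbut-3-yn-2-yl)oxy]benzaldehyde
Conditions: K2CO3 (1.05 equiv), KI (cat.), CuI (cat.), acetone, 50 °C, argon
Reagents that add atoms: 3-chloro-3-methylbut-1-yne (2), C#CC(C)(C)Cl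
Why: Copper-assisted O-alkylation with the tertiary propargylic chloride should take place at the more acidic 4-OH (para to the formyl group) when only one equivalent of mild base is present.

Step 2
Reactants: 3 2-bromo-5-hydroxy-4-[(2-methylbut-3-yn-2-yl)oxy]benzaldehyde
Product: 4 2-bromo-4-[(2-methylbut-3-yn-2-yl)oxy]-5-[(triisopropylsilyl)oxy]benzaldehyde
Conditions: TIPSCl, imidazole, DMF, rt
Reagents that add atoms: triisopropylsilyl chloride, CC(C)[Si](Cl)(C(C)C)C(C)C
Why: Imidazole-promoted silylation of the remaining phenol gives a bulky silyl ether that should withstand the later thermal, hydride and basic steps.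

Step 3
Reactants: 4 2-bromo-4-[(2-methylbut-3-yn-2-yl)oxy]-5-[(triisopropylsilyl)oxy]benzaldehyde
Product: 6 5-bromo-2,2-dimethyl-8-[(triisopropylsilyl)oxy]-2H-chromene-6-carbaldehyde, via ortho-allenylphenol 5 (not isolated)
Conditions: PhNEt2, 180 °C
Reagents that add atoms: none
Why: Aryl propargyl ether Claisen rearrangement to the only free ortho carbon gives allenylphenol 5, which closes ring D by a 1,5-hydrogen shift and oxa-6π electrocyclisation.

Step 4
Reactants: 6 5-bromo-2,2-dimethyl-8-[(triisopropylsilyl)oxy]-2H-chromene-6-carbaldehyde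
Product: 7 (1aS,7bS)-7-bromo-2,2-dimethyl-4-[(triisopropylsilyl)oxy]-1a,7b-dihydro-2H-oxireno[2,3-c]chromene-6-carbaldehyde
Conditions: (S,S)-(salen)MnCl [salen = N,N'-bis(3,5-di-tert-butylsalicylidene)cyclohexane-1,2-diamine dianion] (5 mol %), mCPBA, NMO, CH2Cl2, −78 °C
Reagents that add atoms: mCPBA, O=C(OO)c1cccc(Cl)c1
Why: Jacobsen–Katsuki epoxidation, for which 2,2-dimethylchromenes are the best substrate class; the (S,S)-salen manganese oxo species should add to the face of C3=C4 that gives the (3S,4S)-epoxide (chroman numbering) by catalyst control.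

Step 5
Reactants: 7 (1aS,7bS)-7-bromo-2,2-dimethyl-4-[(triisopropylsilyl)oxy]-1a,7b-dihydro-2H-oxireno[2,3-c]chromene-6-carbaldehyde
Product: 8 (3S)-5-bromo-6-(hydroxymethyl)-2,2-dimethyl-8-[(triisopropylsilyl)oxy]chroman-3-ol
Conditions: LiAlH4, THF, 0 °C; then H2O
Reagents that add atoms: none
Why: Hydride should open the epoxide by SN2 attack at benzylic C4 (C3 is neopentyl-like next to the gem-dimethyl carbon), so the C3–O bond keeps its S configuration; the aldehyde is reduced in the same operation, and a Lewis-acidic hydride system is avoided because it could deoxygenate the para-alkoxybenzylic alcohol.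

Step 6
Reactants: 8 (3S)-5-bromo-6-(hydroxymethyl)-2,2-dimethyl-8-[(triisopropylsilyl)oxy]chroman-3-ol
Product: 9 (3S)-5-bromo-3-hydroxy-2,2-dimethyl-8-[(triisopropylsilyl)oxy]chromane-6-carbaldehyde
Conditions: MnO2 (activated, excess), CH2Cl2, rt
Reagents that add atoms: none
Why: Activated MnO2 oxidises only the benzylic primary alcohol and should leave the secondary aliphatic alcohol untouched (chemoselective benzylic oxidation).

Step 7
Reactants: 9 (3S)-5-bromo-3-hydroxy-2,2-dimethyl-8-[(triisopropylsilyl)oxy]chromane-6-carbaldehyde; 10 tributyl(3-methylbut-2-en-1-yl)stannane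
Product: 11 (3S)-3-hydroxy-2,2-dimethyl-5-(3-methylbut-2-en-1-yl)-8-[(triisopropylsilyl)oxy]chromane-6-carbaldehyde
Conditions: Pd(PPh3)4 (5 mol %), toluene, 100 °C
Reagents that add atoms: tributyl(3-methylbut-2-en-1-yl)stannane (10), CCCC[Sn](CCCC)(CCCC)CC=C(C)C
Why: Stille coupling at the aryl bromide, which the ortho formyl group activates towards zerovalent palladium; the prenylstannane should transfer through its α carbon to give the linear prenyl arene.

Step 8
Reactants: 11 (3S)-3-hydroxy-2,2-dimethyl-5-(3-methylbut-2-en-1-yl)-8-[(triisopropylsilyl)oxy]chromane-6-carbaldehyde; 12 nitromethane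
Product: 13 (3S)-6-[(1R)-1-hydroxy-2-nitroethyl]-2,2-dimethyl-5-(3-methylbut-2-en-1-yl)-8-[(triisopropylsilyl)oxy]chroman-3-ol
Conditions: Cu(OAc)2·H2O (5 mol %), indane-fused bis(oxazoline) ligand (inda-box, enantiomer that gives the R alcohol, 5.5 mol %), MeNO2 (10 equiv), EtOH, rt
Reagents that add atoms: nitromethane (12), C[N+](=O)[O-]
Why: Catalytic asymmetric Henry reaction; the chiral copper acetate–bis(oxazoline) complex binds the aldehyde and delivers the nitronate to one carbonyl face, so the (R)-carbinol (the future C2 of ring C) is set by catalyst control.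

Step 9
Reactants: 13 (3S)-6-[(1R)-1-hydroxy-2-nitroethyl]-2,2-dimethyl-5-(3-methylbut-2-en-1-yl)-8-[(triisopropylsilyl)oxy]chroman-3-ol
Product: 14 (3S)-6-[(1R)-2-amino-1-hydroxyethyl]-2,2-dimethyl-5-(3-methylbut-2-en-1-yl)-8-[(triisopropylsilyl)oxy]chroman-3-ol
Conditions: Zn dust, AcOH, EtOH, 0 °C to rt
Reagents that add atoms: none
Why: Dissolving-metal reduction of the aliphatic nitro group to the primary amine under mildly acidic conditions should avoid retro-Henry cleavage and leave the alkene, silyl ether and carbinol centre alone.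

Step 10
Reactants: 15 2-bromo-4-hydroxybenzaldehyde; 16 1-bromo-3-methylbut-2-ene
Product: 17 2-bromo-4-[(3-methylbut-2-en-1-yl)oxy]benzaldehyde
Conditions: K2CO3, acetone, reflux
Reagents that add atoms: 1-bromo-3-methylbut-2-ene (16), CC(C)=CCBr
Why: Williamson etherification of the phenoxide with the primary allylic bromide (SN2).

Step 11
Reactants: 17 2-bromo-4-[(3-methylbut-2-en-1-yl)oxy]benzaldehyde
Product: 19 2-bromo-4-hydroxy-5-(2-methylbut-3-en-2-yl)benzaldehyde, via dienone 18 (not isolated)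
Conditions: PhNEt2, 190 °C, sealed tube
Reagents that add atoms: none
Why: Aromatic Claisen rearrangement; the [3,3] shift inverts the prenyl unit and should deliver its tertiary carbon to C5, the ortho carbon not flanked by bromine, after which dienone 18 tautomerises to the phenol.

Step 12
Reactants: 19 2-bromo-4-hydroxy-5-(2-methylbut-3-en-2-yl)benzaldehyde
Product: 20 2-bromo-4-[(tert-butyldimethylsilyl)oxy]-5-(2-methylbut-3-en-2-yl)benzaldehyde
Conditions: TBSCl, imidazole, DMF, 40 °C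
Reagents that add atoms: tert-butyldimethylsilyl chloride, CC(C)(C)[Si](C)(C)Cl
Why: Imidazole-promoted silylation masks the phenol for the copper-catalysed etherification; the neighbouring quaternary carbon shields the silyl ether afterwards.

Step 13
Reactants: 14 (3S)-6-[(1R)-2-amino-1-hydroxyethyl]-2,2-dimethyl-5-(3-methylbut-2-en-1-yl)-8-[(triisopropylsilyl)oxy]chroman-3-ol; 20 2-bromo-4-[(tert-butyldimethylsilyl)oxy]-5-(2-methylbut-3-en-2-yl)benzaldehyde
Product: 22 (3S)-6-[(1R)-2-({[2-bromo-4-(tert-butyldimethylsilyloxy)-5-(2-methylbut-3-en-2-yl)phenyl]methyl}amino)-1-hydroxyethyl]-2,2-dimethyl-5-(3-methylbut-2-en-1-yl)-8-(triisopropylsilyloxy)chroman-3-ol, via imine 21 (not isolated)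
Conditions: MgSO4, CH2Cl2, rt; then NaBH(OAc)3, AcOH (cat.), 0 °C to rt
Reagents that add atoms: none
Why: Reductive amination: the primary amine condenses with the aldehyde to imine 21, which NaBH(OAc)3 reduces without touching the aryl bromide, alkenes or silyl ethers, and the carbinol centre is not involved.

Step 14
Reactants: 22 (3S)-6-[(1R)-2-({[2-bromo-4-(tert-butyldimethylsilyloxy)-5-(2-methylbut-3-en-2-yl)phenyl]methyl}amino)-1-hydroxyethyl]-2,2-dimethyl-5-(3-methylbut-2-en-1-yl)-8-(triisopropylsilyloxy)chroman-3-ol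
Product: 23 (3S)-6-[(2R)-8-(tert-butyldimethylsilyloxy)-7-(2-methylbut-3-en-2-yl)-2,3,4,5-tetrahydro-1,4-benzoxazepin-2-yl]-2,2-dimethyl-5-(3-methylbut-2-en-1-yl)-8-(triisopropylsilyloxy)chroman-3-ol
Conditions: CuI (10 mol %), 3,4,7,8-tetramethyl-1,10-phenanthroline (20 mol %), Cs2CO3, toluene, 110 °C
Reagents that add atoms: none
Why: Intramolecular Ullmann-type C–O coupling closes the seven-membered ring by attack of the benzylic alkoxide on the ring-A C–Br carbon (N-arylation would need a four-membered ring); the C–O bond of the stereocentre is not broken, so its R configuration is retained.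

Step 15
Reactants: 23 (3S)-6-[(2R)-8-(tert-butyldimethylsilyloxy)-7-(2-methylbut-3-en-2-yl)-2,3,4,5-tetrahydro-1,4-benzoxazepin-2-yl]-2,2-dimethyl-5-(3-methylbut-2-en-1-yl)-8-(triisopropylsilyloxy)chroman-3-ol
Product: 26 (3S)-6-[(2S)-7-(tert-butyldimethylsilyloxy)-6-(2-methylbut-3-en-2-yl)chroman-2-yl]-2,2-dimethyl-5-(3-methylbut-2-en-1-yl)-8-(triisopropylsilyloxy)chroman-3-ol, via hydrazide adduct 24 (not isolated), via isodiazene 25 (not isolated)
Conditions: N-(benzyloxy)-N-(pivaloyloxy)-4-(trifluoromethyl)benzamide (1.5 equiv), THF, 45 °C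
Reagents that add atoms: none
Why: The ring amine attacks the electrophilic nitrogen of the anomeric amide (pivalate leaves) to give hydrazide 24, which expels benzyl 4-(trifluoromethyl)benzoate to form isodiazene 25; loss of N2 from 25 leaves a singlet biradical at C4 and C3 that collapses to the C3–C4 bond. The closest known reaction type is nitrogen deletion of secondary benzylic amines with an anomeric amide, including ring contraction of cyclic amines, itself a variant of the 1,1-diazene (Overberger–Lombardino) extrusion. Ring C closes as a six-membered ring by radical–radical recombination of the tethered 1,6-biradical, the seven-membered oxazepine contracting by one atom. No stereocentre is formed: C2 lies outside the reacting C3–N–C4 unit and keeps its configuration, the (2R) descriptor of 23 becoming (2S) in 26 only because the CIP priorities change. The step needs recombination to outrun scission of the O1–C2 bond of the biradical (which would give a ring-A ortho-quinone methide and a styrene) and 1,5-hydrogen transfer; the benzylic C4 radical on ring A, para to O7, lets N2 leave at 45 °C, and the O1–C2 tether keeps both radical centres in contact so that barrierless coupling should beat the activated fragmentation.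

Step 16
Reactants: 26 (3S)-6-[(2S)-7-(tert-butyldimethylsilyloxy)-6-(2-methylbut-3-en-2-yl)chroman-2-yl]-2,2-dimethyl-5-(3-methylbut-2-en-1-yl)-8-(triisopropylsilyloxy)chroman-3-ol
Product: 27 (3S)-6-[(2S)-7-hydroxy-6-(2-methylbut-3-en-2-yl)chroman-2-yl]-2,2-dimethyl-5-(3-methylbut-2-en-1-yl)chromane-3,8-diol
Conditions: Bu4NF, AcOH, THF, 0 °C to rt
Reagents that add atoms: none
Why: Fluoride cleaves both aryl silyl ethers through Si–F bond formation, and the AcOH buffer should protect the electron-rich phenols and the benzylic ether of ring C from base.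

Compound list
1 | 2-bromo-4,5-dihydroxybenzaldehyde | O=Cc1cc(O)c(O)cc1Br | starting material
2 | 3-chloro-3-methylbut-1-yne | C#CC(C)(C)Cl | starting material
3 | 2-bromo-5-hydroxy-4-[(2-methylbut-3-yn-2-yl)oxy]benzaldehyde | O=Cc1cc(O)c(OC(C)(C)C#C)cc1Br | intermediate
4 | 2-bromo-4-[(2-methylbut-3-yn-2-yl)oxy]-5-[(triisopropylsilyl)oxy]benzaldehyde | O=Cc1cc(O[Si](C(C)C)(C(C)C)C(C)C)c(OC(C)(C)C#C)cc1Br | intermediate
5 | 2-bromo-4-hydroxy-3-(3-methylbuta-1,2-dien-1-yl)-5-[(triisopropylsilyl)oxy]benzaldehyde (ortho-allenylphenol) | O=Cc1cc(O[Si](C(C)C)(C(C)C)C(C)C)c(O)c(C=C=C(C)C)c1Br | intermediate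
6 | 5-bromo-2,2-dimethyl-8-[(triisopropylsilyl)oxy]-2H-chromene-6-carbaldehyde | O=Cc1cc(O[Si](C(C)C)(C(C)C)C(C)C)c2OC(C)(C)C=Cc2c1Br | intermediate
7 | (1aS,7bS)-7-bromo-2,2-dimethyl-4-[(triisopropylsilyl)oxy]-1a,7b-dihydro-2H-oxireno[2,3-c]chromene-6-carbaldehyde | O=Cc1cc(O[Si](C(C)C)(C(C)C)C(C)C)c2OC(C)(C)[C@H]3O[C@H]3c2c1Br | intermediate
8 | (3S)-5-bromo-6-(hydroxymethyl)-2,2-dimethyl-8-[(triisopropylsilyl)oxy]chroman-3-ol | OCc1cc(O[Si](C(C)C)(C(C)C)C(C)C)c2OC(C)(C)[C@@H](O)Cc2c1Br | intermediate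
9 | (3S)-5-bromo-3-hydroxy-2,2-dimethyl-8-[(triisopropylsilyl)oxy]chromane-6-carbaldehyde | O=Cc1cc(O[Si](C(C)C)(C(C)C)C(C)C)c2OC(C)(C)[C@@H](O)Cc2c1Br | intermediate
10 | tributyl(3-methylbut-2-en-1-yl)stannane | CCCC[Sn](CCCC)(CCCC)CC=C(C)C | starting material
11 | (3S)-3-hydroxy-2,2-dimethyl-5-(3-methylbut-2-en-1-yl)-8-[(triisopropylsilyl)oxy]chromane-6-carbaldehyde | O=Cc1cc(O[Si](C(C)C)(C(C)C)C(C)C)c2OC(C)(C)[C@@H](O)Cc2c1CC=C(C)C | intermediate
12 | nitromethane | C[N+](=O)[O-] | starting material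
13 | (3S)-6-[(1R)-1-hydroxy-2-nitroethyl]-2,2-dimethyl-5-(3-methylbut-2-en-1-yl)-8-[(triisopropylsilyl)oxy]chroman-3-ol | O[C@@H](C[N+](=O)[O-])c1cc(O[Si](C(C)C)(C(C)C)C(C)C)c2OC(C)(C)[C@@H](O)Cc2c1CC=C(C)C | intermediate
14 | (3S)-6-[(1R)-2-amino-1-hydroxyethyl]-2,2-dimethyl-5-(3-methylbut-2-en-1-yl)-8-[(triisopropylsilyl)oxy]chroman-3-ol | NC[C@H](O)c1cc(O[Si](C(C)C)(C(C)C)C(C)C)c2OC(C)(C)[C@@H](O)Cc2c1CC=C(C)C | intermediate
15 | 2-bromo-4-hydroxybenzaldehyde | O=Cc1ccc(O)cc1Br | starting material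
16 | 1-bromo-3-methylbut-2-ene (prenyl bromide) | CC(C)=CCBr | starting material
17 | 2-bromo-4-[(3-methylbut-2-en-1-yl)oxy]benzaldehyde | O=Cc1ccc(OCC=C(C)C)cc1Br | intermediate
18 | 3-bromo-4-formyl-6-(2-methylbut-3-en-2-yl)cyclohexa-2,4-dien-1-one (dienone) | O=CC1=CC(C(C)(C)C=C)C(=O)C=C1Br | intermediate
19 | 2-bromo-4-hydroxy-5-(2-methylbut-3-en-2-yl)benzaldehyde | O=Cc1cc(C(C)(C)C=C)c(O)cc1Br | intermediate
20 | 2-bromo-4-[(tert-butyldimethylsilyl)oxy]-5-(2-methylbut-3-en-2-yl)benzaldehyde | O=Cc1cc(C(C)(C)C=C)c(O[Si](C)(C)C(C)(C)C)cc1Br | intermediate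
21 | (E)-imine of 14 and 20: (3S)-6-[(1R)-2-({[2-bromo-4-(tert-butyldimethylsilyloxy)-5-(2-methylbut-3-en-2-yl)phenyl]methylidene}amino)-1-hydroxyethyl]-2,2-dimethyl-5-(3-methylbut-2-en-1-yl)-8-(triisopropylsilyloxy)chroman-3-ol | C=CC(C)(C)c1cc(/C=N/C[C@H](O)c2cc(O[Si](C(C)C)(C(C)C)C(C)C)c3OC(C)(C)[C@@H](O)Cc3c2CC=C(C)C)c(Br)cc1O[Si](C)(C)C(C)(C)C | intermediate
22 | (3S)-6-[(1R)-2-({[2-bromo-4-(tert-butyldimethylsilyloxy)-5-(2-methylbut-3-en-2-yl)phenyl]methyl}amino)-1-hydroxyethyl]-2,2-dimethyl-5-(3-methylbut-2-en-1-yl)-8-(triisopropylsilyloxy)chroman-3-ol | C=CC(C)(C)c1cc(CNC[C@H](O)c2cc(O[Si](C(C)C)(C(C)C)C(C)C)c3OC(C)(C)[C@@H](O)Cc3c2CC=C(C)C)c(Br)cc1O[Si](C)(C)C(C)(C)C | intermediate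
23 | (3S)-6-[(2R)-8-(tert-butyldimethylsilyloxy)-7-(2-methylbut-3-en-2-yl)-2,3,4,5-tetrahydro-1,4-benzoxazepin-2-yl]-2,2-dimethyl-5-(3-methylbut-2-en-1-yl)-8-(triisopropylsilyloxy)chroman-3-ol | C=CC(C)(C)c1cc2CNC[C@@H](c3cc(O[Si](C(C)C)(C(C)C)C(C)C)c4OC(C)(C)[C@@H](O)Cc4c3CC=C(C)C)Oc2cc1O[Si](C)(C)C(C)(C)C | intermediate
24 | N-(benzyloxy)-N-{(2R)-8-(tert-butyldimethylsilyloxy)-2-[(3S)-3-hydroxy-2,2-dimethyl-5-(3-methylbut-2-en-1-yl)-8-(triisopropylsilyloxy)chroman-6-yl]-7-(2-methylbut-3-en-2-yl)-2,3-dihydro-1,4-benzoxazepin-4(5H)-yl}-4-(trifluoromethyl)benzamide (hydrazide adduct) | C=CC(C)(C)c1cc2CN(N(OCc5ccccc5)C(=O)c5ccc(cc5)C(F)(F)F)C[C@@H](c3cc(O[Si](C(C)C)(C(C)C)C(C)C)c4OC(C)(C)[C@@H](O)Cc4c3CC=C(C)C)Oc2cc1O[Si](C)(C)C(C)(C)C | intermediate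
25 | isodiazene (1,1-diazene at N4) of 23 | C=CC(C)(C)c1cc2C[N+](=[N-])C[C@@H](c3cc(O[Si](C(C)C)(C(C)C)C(C)C)c4OC(C)(C)[C@@H](O)Cc4c3CC=C(C)C)Oc2cc1O[Si](C)(C)C(C)(C)C | intermediate
26 | (3S)-6-[(2S)-7-(tert-butyldimethylsilyloxy)-6-(2-methylbut-3-en-2-yl)chroman-2-yl]-2,2-dimethyl-5-(3-methylbut-2-en-1-yl)-8-(triisopropylsilyloxy)chroman-3-ol | C=CC(C)(C)c1cc2CC[C@@H](c3cc(O[Si](C(C)C)(C(C)C)C(C)C)c4OC(C)(C)[C@@H](O)Cc4c3CC=C(C)C)Oc2cc1O[Si](C)(C)C(C)(C)C | intermediate
27 | (3S)-6-[(2S)-7-hydroxy-6-(2-methylbut-3-en-2-yl)chroman-2-yl]-2,2-dimethyl-5-(3-methylbut-2-en-1-yl)chromane-3,8-diol (CNP0323011.1) | C=CC(C)(C)c1cc2c(cc1O)O[C@H](c1cc(O)c3c(c1CC=C(C)C)C[C@H](O)C(C)(C)O3)CC2 | target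

Total step count: 16. Longest linear sequence: 13 steps (steps 1 to 9, then 13 to 16); steps 10 to 12 make the ring-A aldehyde in a side branch.

Steps most likely to fail

Step 15 (key step). After loss of N2 the C3/C4 biradical may cleave its O1–C2 bond (a retro-[4+2] to a ring-A ortho-quinone methide and a ring-B styrene, which would recombine without stereocontrol or polymerise). Amination of the hindered ring nitrogen by the bulky anomeric amide may also be slow. The fallback is the classical Overberger–Lombardino sequence; it sets out from 23 and comes back at 26. Nitrosation of 23 with tert-butyl nitrite in CH2Cl2 should give the N-nitroso benzoxazepine F1. Zn dust in AcOH should reduce it to the N-amino benzoxazepine F2. Oxidation of F2 with HgO (divalent mercury oxide) at 0 °C should generate isodiazene 25 at low temperature, where barrierless radical-pair collapse is favoured further over the activated O1–C2 scission, and give 26.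

Step 14. Chelation of copper by the 1,2-amino alcohol, slow oxidative addition to the electron-rich aryl bromide and the strain of the seven-membered transition state may stall ring closure or divert it to hydrodebromination. The fallback sets out from 22 and comes back at 23. 2-Nitrobenzenesulfonyl chloride and Et3N should convert 22 into the N-(2-nitrobenzenesulfonyl) amino alcohol F3, which removes the basic NH and biases the chain towards cyclisation. Palladium-catalysed intramolecular etherification (Pd(OAc)2, 2-(di-tert-butylphosphino)-1,1'-binaphthyl, Cs2CO3, toluene, 70 °C) should then give the N-(2-nitrobenzenesulfonyl) benzoxazepine F4. Thiophenol and K2CO3 in DMF should remove the sulfonyl group and give 23.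

Step 11. The liberated ortho-(1,1-dimethylallyl)phenol can react on at 190 °C (abnormal Claisen rearrangement, ring closure to a dihydrobenzofuran, loss of the allyl unit), and part of the allyl group may go to C3. The fallback sets out from 17 and comes back at 19. The rearrangement is run in N,N-diethylaniline with acetic anhydride and NaOAc, so that the phenol is intercepted as it forms as the aryl acetate F5, which cannot enter these follow-up reactions and should be separable from any C3 isomer. K2CO3 in MeOH at 0 °C should then cleave the acetate and give 19.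

Further compounds
F1 | step 15 | (3S)-6-[(2R)-8-(tert-butyldimethylsilyloxy)-7-(2-methylbut-3-en-2-yl)-4-nitroso-2,3,4,5-tetrahydro-1,4-benzoxazepin-2-yl]-2,2-dimethyl-5-(3-methylbut-2-en-1-yl)-8-(triisopropylsilyloxy)chroman-3-ol | C=CC(C)(C)c1cc2CN(N=O)C[C@@H](c3cc(O[Si](C(C)C)(C(C)C)C(C)C)c4OC(C)(C)[C@@H](O)Cc4c3CC=C(C)C)Oc2cc1O[Si](C)(C)C(C)(C)C
F2 | step 15 | (3S)-6-[(2R)-4-amino-8-(tert-butyldimethylsilyloxy)-7-(2-methylbut-3-en-2-yl)-2,3,4,5-tetrahydro-1,4-benzoxazepin-2-yl]-2,2-dimethyl-5-(3-methylbut-2-en-1-yl)-8-(triisopropylsilyloxy)chroman-3-ol | C=CC(C)(C)c1cc2CN(N)C[C@@H](c3cc(O[Si](C(C)C)(C(C)C)C(C)C)c4OC(C)(C)[C@@H](O)Cc4c3CC=C(C)C)Oc2cc1O[Si](C)(C)C(C)(C)C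
F3 | step 14 | N-{[2-bromo-4-(tert-butyldimethylsilyloxy)-5-(2-methylbut-3-en-2-yl)phenyl]methyl}-N-{(2R)-2-hydroxy-2-[(3S)-3-hydroxy-2,2-dimethyl-5-(3-methylbut-2-en-1-yl)-8-(triisopropylsilyloxy)chroman-6-yl]ethyl}-2-nitrobenzenesulfonamide | C=CC(C)(C)c1cc(CN(C[C@H](O)c2cc(O[Si](C(C)C)(C(C)C)C(C)C)c3OC(C)(C)[C@@H](O)Cc3c2CC=C(C)C)S(=O)(=O)c2ccccc2[N+](=O)[O-])c(Br)cc1O[Si](C)(C)C(C)(C)C
F4 | step 14 | (3S)-6-[(2R)-8-(tert-butyldimethylsilyloxy)-7-(2-methylbut-3-en-2-yl)-4-(2-nitrobenzenesulfonyl)-2,3,4,5-tetrahydro-1,4-benzoxazepin-2-yl]-2,2-dimethyl-5-(3-methylbut-2-en-1-yl)-8-(triisopropylsilyloxy)chroman-3-ol | C=CC(C)(C)c1cc2CN(S(=O)(=O)c5ccccc5[N+](=O)[O-])C[C@@H](c3cc(O[Si](C(C)C)(C(C)C)C(C)C)c4OC(C)(C)[C@@H](O)Cc4c3CC=C(C)C)Oc2cc1O[Si](C)(C)C(C)(C)C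
F5 | step 11 | 5-bromo-4-formyl-2-(2-methylbut-3-en-2-yl)phenyl acetate | O=Cc1cc(C(C)(C)C=C)c(OC(C)=O)cc1Br
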